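**Retrosynthetic overview**
1. The segment O–C4(H)–C5H2–C6(Me)=C7H–C8H2 holds the tetronic acid ring oxygen, its stereocentre C4 and the Z-trisubstituted alkene. It is a 4-methyl-3,6-dihydro-2H-pyran that lacks only the O–C8 bond. This temporary six-membered ring is made by a catalytic asymmetric hetero-Diels–Alder reaction of isoprene with ethyl glyoxylate, which sets C4 (S) and locks C6=C7 cis.
2. Propionyl bromide cleaves the O–C8 bond, which is not in the target. Its acyl part becomes C1, C2 and the 2-methyl group of the tetronic acid. Its bromide is the leaving group for the C8–C9 coupling with a chiral-pool C9–C11 Grignard reagent that brings C10 (S).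
3. C11 is oxidised and olefinated to the E-alkenylboronate (C11=C12). A Dieckmann closure (C2–C3) then forms the tetronic acid ring around the former pyran oxygen.
4. For the lactam, hept-6-yn-1-ol is converted into the E-iodoalkene (C13=C14) and then the aldehyde. Glyoxylic acid condensation (C18=C19) gives a hydroxybutenolide, and isopentylamine turns it into the lactam by reductive amination and lactamisation.
5. The last bond is C12–C13 (Suzuki–Miyaura). Ring order: dihydropyran (temporary), opened, then tetronic acid; separately hydroxybutenolide, then lactam.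

Key step: step 1

Remark (numbering): C1 = lactone C=O, C2 = C–CH3, C3 = C–OH, C4 = ring CH–O. The chain runs C5 to C17. C18 = lactam C4, C19 = lactam C3–H, C20 = lactam C=O, C21 = lactam CH2–N.
Remark (assumption): the (S)-BINOL–Ti catalyst is assumed to give the (S)-adduct, by analogy with the glyoxylate-ene reaction, where (R)-BINOL gives (R)-α-hydroxy esters. If the sense proves opposite, the other ligand enantiomer is used.

**Step 1**
Reactants: 1 isoprene; 2 ethyl glyoxylate
Product: 3 ethyl (2S)-4-methyl-3,6-dihydro-2H-pyran-2-carboxylate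
Conditions: (S)-BINOL (10 mol %), TiCl2(OiPr)2 (10 mol %), 4 Å MS, CH2Cl2, −30 °C, excess 1, freshly cracked 2
Reagents that add atoms: none
Why: The Ti-bound glyoxylate C=O (2π) adds across s-cis isoprene (4π) in a concerted but strongly asynchronous [4+2] hetero-Diels–Alder reaction that forms C4–C5 ahead of O–C8; the closest known reaction type is the BINOL–Ti, BINOL–Al or bis(oxazoline)–Cu catalysed glyoxylate hetero-Diels–Alder reaction of simple 1,3-dienes, isoprene included. The 3,6-dihydro-2H-pyran ring is closed by intermolecular [4+2] cycloaddition, so C6=C7 is born inside a six-membered ring and must hold C5 and C8 on the same side, which is the later Z geometry. C4 is the only new stereocentre and is set by the catalyst, because the chelated glyoxylate is shielded on one face by the BINOL ligand. Regioselectivity (4-methyl, not 5-methyl) follows from attack of the more nucleophilic CH2 terminus next to C(Me), which develops tertiary allyl cation character at C6, on the aldehyde carbon. The selectivity the step needs is periselectivity against the glyoxylate-ene reaction of the isoprene methyl group; low temperature, excess diene and the choice of BINOL–metal catalyst address this, and the acyclic ene adduct should be separable.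

**Step 2**
Reactants: 3 ethyl (2S)-4-methyl-3,6-dihydro-2H-pyran-2-carboxylate; 4 propionyl bromide
Product: 5 ethyl (2S,4Z)-6-bromo-4-methyl-2-(propanoyloxy)hex-4-enoate
Conditions: 4 (1.1 equiv), ZnBr2 (5 mol %), CH2Cl2, −20 → 0 °C
Reagents that add atoms: none
Why: In this Lewis-acid-catalysed acylative cleavage of a cyclic allylic ether with an acyl bromide, O-acylation gives an acyloxonium ion that bromide should open by SN2 attack at the primary, prenyl-type allylic C8 rather than at the secondary, ester-deactivated C4, so the C4–O bond and its (S) configuration stay untouched, the ring-enforced cis geometry is released as the Z-alkene, and all atoms of 4 are used.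

**Step 3**
Reactants: 6 (2R)-3-bromo-2-methylpropan-1-ol
Product: 7 [(2R)-3-bromo-2-methylpropoxy](triethyl)silane
Conditions: TESCl, imidazole, CH2Cl2, 0 °C
Reagents that add atoms: chlorotriethylsilane, CC[Si](Cl)(CC)CC
Why: Imidazole-assisted silylation of a primary alcohol masks the O–H for Grignard formation, and the stereocentre (future C10) is not involved.

**Step 4**
Reactants: 5 ethyl (2S,4Z)-6-bromo-4-methyl-2-(propanoyloxy)hex-4-enoate; 7 [(2R)-3-bromo-2-methylpropoxy](triethyl)silane
Product: 10 ethyl (2S,4Z,8S)-9-hydroxy-4,8-dimethyl-2-(propanoyloxy)non-4-enoate, via {(2R)-2-methyl-3-[(triethylsilyl)oxy]propyl}magnesium bromide 8 (not isolated), via ethyl (2S,4Z,8S)-4,8-dimethyl-2-(propanoyloxy)-9-[(triethylsilyl)oxy]non-4-enoate 9 (not isolated)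
Conditions: 7, Mg, THF, rt; slow addition to 5, Li2CuCl4 (5 mol %), THF, −78 → −40 °C; then 1 M HCl, THF, 0 °C
Reagents that add atoms: none
Why: Copper-catalysed Grignard cross-coupling (Kochi type) of a primary γ,γ-disubstituted allylic bromide should go by direct SN2 substitution at C8 with retention of the Z geometry and faster than ester attack at −78 °C under slow inverse addition, C10 (S) comes in unchanged from the chiral pool, and the acid quench removes the labile primary TES ether.

**Step 5**
Reactants: 10 ethyl (2S,4Z,8S)-9-hydroxy-4,8-dimethyl-2-(propanoyloxy)non-4-enoate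
Product: 11 ethyl (2S,4Z,8S)-4,8-dimethyl-9-oxo-2-(propanoyloxy)non-4-enoate
Conditions: PhI(OAc)2, TEMPO (10 mol %), CH2Cl2, rt
Reagents that add atoms: none
Why: TEMPO/PhI(OAc)2 oxidation stops at the aldehyde under essentially neutral conditions, so the α-stereocentre C10, the alkene and both esters should be left intact.

**Step 6**
Reactants: 11 ethyl (2S,4Z,8S)-4,8-dimethyl-9-oxo-2-(propanoyloxy)non-4-enoate
Product: 12 ethyl (2S,4Z,8S,9E)-4,8-dimethyl-2-(propanoyloxy)-10-(4,4,5,5-tetramethyl-1,3,2-dioxaborolan-2-yl)deca-4,9-dienoate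
Conditions: Cl2CHBpin, CrCl2, LiI, THF, rt
Reagents that add atoms: 2-(dichloromethyl)-4,4,5,5-tetramethyl-1,3,2-dioxaborolane, ClC(Cl)B1OC(C)(C)C(C)(C)O1
Why: In the boron variant of the Takai–Utimoto olefination the gem-dichromium reagent from the dihalomethylboronate adds to the aldehyde and eliminates to the E-alkenylboronate (C11=C12), and the non-basic Cr(II) medium should neither epimerise C10 nor touch the esters.

**Step 7**
Reactants: 12 ethyl (2S,4Z,8S,9E)-4,8-dimethyl-2-(propanoyloxy)-10-(4,4,5,5-tetramethyl-1,3,2-dioxaborolan-2-yl)deca-4,9-dienoate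
Product: 13 (5S)-5-[(2Z,6S,7E)-2,6-dimethyl-8-(4,4,5,5-tetramethyl-1,3,2-dioxaborolan-2-yl)octa-2,7-dien-1-yl]-4-hydroxy-3-methylfuran-2(5H)-one
Conditions: LiHMDS (3 equiv), THF, −78 → −20 °C; then cold 1 M HCl
Reagents that add atoms: none
Why: In this Dieckmann (intramolecular Claisen) condensation the propionate enolate (C2) attacks the ethyl ester carbonyl (C3) in a 5-exo-trig closure and the product is drained as its stabilised tetronate anion, a reaction type known to preserve the configuration of α-acyloxy esters at low temperature, while the hindered amide base should leave the pinacol boronate alone.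

**Step 8**
Reactants: 14 hept-6-yn-1-ol
Product: 16 (6E)-7-iodo-6-methylhept-6-en-1-ol, via dimethyl{(1E)-7-[(dimethylalumanyl)oxy]-2-methylhept-1-en-1-yl}alumane 15 (not isolated)
Conditions: AlMe3 (3 equiv), Cp2ZrCl2 (25 mol %), CH2Cl2, 0 °C → rt; then I2, THF, −30 °C
Reagents that add atoms: trimethylaluminium, C[Al](C)C; iodine, II
Why: Negishi zirconium-catalysed methylalumination adds Me and Al syn across the terminal alkyne with Al at the terminus, and iodinolysis with retention gives the E-trisubstituted iodoalkene (C13=C14), the hydroxyl being masked in situ as its aluminium alkoxide.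

**Step 9**
Reactants: 16 (6E)-7-iodo-6-methylhept-6-en-1-ol
Product: 17 (6E)-7-iodo-6-methylhept-6-enal
Conditions: PhI(OAc)2, TEMPO (10 mol %), CH2Cl2, rt
Reagents that add atoms: none
Why: TEMPO/PhI(OAc)2 oxidation of a primary alcohol stops at the aldehyde and should leave the alkenyl iodide untouched.

**Step 10**
Reactants: 17 (6E)-7-iodo-6-methylhept-6-enal; 18 glyoxylic acid (as monohydrate)
Product: 19 5-hydroxy-4-[(4E)-5-iodo-4-methylpent-4-en-1-yl]furan-2(5H)-one (racemic lactol)
Conditions: morpholine·HCl, dioxane/H2O, reflux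
Reagents that add atoms: none
Why: Amine-mediated aldol condensation of an α-methylene aldehyde with glyoxylic acid (enamine addition, then dehydration) forms C18=C19, and the resulting Z-formyl acrylic acid closes to its cyclic lactol, a known entry to 4-alkyl-5-hydroxybutenolides that places the alkyl chain β to the carbonyl as the lactam requires.

**Step 11**
Reactants: 19 5-hydroxy-4-[(4E)-5-iodo-4-methylpent-4-en-1-yl]furan-2(5H)-one; 20 3-methylbutan-1-amine
Product: 22 4-[(4E)-5-iodo-4-methylpent-4-en-1-yl]-1-(3-methylbutyl)-1,5-dihydro-2H-pyrrol-2-one, via (2Z,7E)-8-iodo-7-methyl-3-{[(3-methylbutyl)amino]methyl}octa-2,7-dienoic acid 21 (not isolated)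
Conditions: 20, AcOH, ClCH2CH2Cl, rt; then NaBH(OAc)3, rt → 50 °C
Reagents that add atoms: none
Why: In this reductive amination–lactamisation cascade the lactol reacts through its open formyl acid form with the amine to an iminium ion at C21, hydride reduction gives the Z-γ-amino acid, and this lactamises spontaneously (5-exo-trig), a sequence with close precedent on 4-alkyl- and 3,4-dihalo-5-hydroxybutenolides that forms no stereocentre.

**Step 12**
Reactants: 13 (5S)-5-[(2Z,6S,7E)-2,6-dimethyl-8-(4,4,5,5-tetramethyl-1,3,2-dioxaborolan-2-yl)octa-2,7-dien-1-yl]-4-hydroxy-3-methylfuran-2(5H)-one; 22 4-[(4E)-5-iodo-4-methylpent-4-en-1-yl]-1-(3-methylbutyl)-1,5-dihydro-2H-pyrrol-2-one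
Product: 23 target
Conditions: Pd(dppf)Cl2 (5 mol %), aq. K3PO4 (4 equiv), THF, 40 °C; then 1 M HCl to pH 3
Reagents that add atoms: none
Why: Suzuki–Miyaura coupling of an E-alkenylboronate with an E-alkenyl iodide forms C12–C13 with retention of both geometries to give the E,E-diene, and the aqueous base only converts the tetronic acid into its inert salt, which is re-protonated on work-up.

**Compound list**
1 | isoprene (2-methylbuta-1,3-diene) | C=CC(C)=C | starting material
2 | ethyl glyoxylate | CCOC(=O)C=O | starting material
3 | ethyl (2S)-4-methyl-3,6-dihydro-2H-pyran-2-carboxylate | CCOC(=O)[C@@H]1CC(C)=CCO1 | intermediate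
4 | propionyl bromide | CCC(=O)Br | starting material
5 | ethyl (2S,4Z)-6-bromo-4-methyl-2-(propanoyloxy)hex-4-enoate | CCOC(=O)[C@H](C/C(C)=C\CBr)OC(=O)CC | intermediate
6 | (2R)-3-bromo-2-methylpropan-1-ol | BrC[C@H](C)CO | starting material
7 | [(2R)-3-bromo-2-methylpropoxy](triethyl)silane | BrC[C@H](C)CO[Si](CC)(CC)CC | intermediate
8 | {(2R)-2-methyl-3-[(triethylsilyl)oxy]propyl}magnesium bromide | Br[Mg]C[C@H](C)CO[Si](CC)(CC)CC | intermediate
9 | ethyl (2S,4Z,8S)-4,8-dimethyl-2-(propanoyloxy)-9-[(triethylsilyl)oxy]non-4-enoate | CCOC(=O)[C@H](C/C(C)=C\CC[C@H](C)CO[Si](CC)(CC)CC)OC(=O)CC | intermediate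
10 | ethyl (2S,4Z,8S)-9-hydroxy-4,8-dimethyl-2-(propanoyloxy)non-4-enoate | CCOC(=O)[C@H](C/C(C)=C\CC[C@H](C)CO)OC(=O)CC | intermediate
11 | ethyl (2S,4Z,8S)-4,8-dimethyl-9-oxo-2-(propanoyloxy)non-4-enoate | CCOC(=O)[C@H](C/C(C)=C\CC[C@H](C)C=O)OC(=O)CC | intermediate
12 | ethyl (2S,4Z,8S,9E)-4,8-dimethyl-2-(propanoyloxy)-10-(4,4,5,5-tetramethyl-1,3,2-dioxaborolan-2-yl)deca-4,9-dienoate | CCOC(=O)[C@H](C/C(C)=C\CC[C@H](C)/C=C/B1OC(C)(C)C(C)(C)O1)OC(=O)CC | intermediate
13 | (5S)-5-[(2Z,6S,7E)-2,6-dimethyl-8-(4,4,5,5-tetramethyl-1,3,2-dioxaborolan-2-yl)octa-2,7-dien-1-yl]-4-hydroxy-3-methylfuran-2(5H)-one | CC1=C(O)[C@H](C/C(C)=C\CC[C@H](C)/C=C/B2OC(C)(C)C(C)(C)O2)OC1=O | intermediate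
14 | hept-6-yn-1-ol | C#CCCCCCO | starting material
15 | dimethyl{(1E)-7-[(dimethylalumanyl)oxy]-2-methylhept-1-en-1-yl}alumane | C[Al](C)/C=C(\C)CCCCCO[Al](C)C | intermediate
16 | (6E)-7-iodo-6-methylhept-6-en-1-ol | I/C=C(\C)CCCCCO | intermediate
17 | (6E)-7-iodo-6-methylhept-6-enal | I/C=C(\C)CCCCC=O | intermediate
18 | glyoxylic acid (used as monohydrate) | O=CC(=O)O | starting material
19 | 5-hydroxy-4-[(4E)-5-iodo-4-methylpent-4-en-1-yl]furan-2(5H)-one | I/C=C(\C)CCCC1=CC(=O)OC1O | intermediate
20 | 3-methylbutan-1-amine (isopentylamine) | CC(C)CCN | starting material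
21 | (2Z,7E)-8-iodo-7-methyl-3-{[(3-methylbutyl)amino]methyl}octa-2,7-dienoic acid | OC(=O)/C=C(\CNCCC(C)C)CCC/C(C)=C/I | intermediate
22 | 4-[(4E)-5-iodo-4-methylpent-4-en-1-yl]-1-(3-methylbutyl)-1,5-dihydro-2H-pyrrol-2-one | I/C=C(\C)CCCC1=CC(=O)N(CCC(C)C)C1 | intermediate
23 | (5S)-4-hydroxy-3-methyl-5-{(2Z,6S,7E,9E)-2,6,10-trimethyl-13-[1-(3-methylbutyl)-5-oxo-2,5-dihydro-1H-pyrrol-3-yl]trideca-2,7,9-trien-1-yl}furan-2(5H)-one | CC1=C(O)[C@H](C/C(C)=C\CC[C@H](C)/C=C/C=C(\C)CCCC2=CC(=O)N(CCC(C)C)C2)OC1=O | target

**Total step count:** 12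
**Longest linear sequence:** 7 steps (1, 2, 4, 5, 6, 7, 12)

**Steps most likely to fail**

Step 2 (acylative ring opening). The acyloxonium ion or the product bromide may ionise to the allyl cation, with loss of the Z geometry or allylic transposition. The activated acyl bromide may also C-acylate the trisubstituted alkene instead of the deactivated ether oxygen. The fallback separates cleavage from acylation, so that no acylium-type electrophile is present while the ring opens. It sets out from 3. Dimethylboron bromide (CH2Cl2, −78 → 0 °C) complexes the ether, delivers bromide to C8 in an SN2 sense, and after mild hydrolytic work-up gives ethyl (2S,4Z)-6-bromo-2-hydroxy-4-methylhex-4-enoate F1. This is propionylated under acid catalysis (propionic anhydride, cat. Sc(OTf)3, MeCN, −20 °C), which avoids base-induced re-closure to the pyran. The fallback comes back to the route at 5.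

Step 1 (hetero-Diels–Alder reaction). The ene pathway through the isoprene methyl group may compete too strongly, facial selectivity on the glyoxylate may be incomplete, and the glyoxylate may oligomerise. The fallback uses an oxygen-activated diene that can only cycloadd, and then removes the extra oxygen. It sets out from 2. Commercial 3-methylbut-2-enal is converted (TBSOTf, Et3N, CH2Cl2, 0 °C) into tert-butyl(dimethyl){[(1E)-3-methylbuta-1,3-dien-1-yl]oxy}silane F2. This undergoes the same BINOL–Ti (or bis(oxazoline)–Cu) catalysed cycloaddition with 2 to give ethyl (2S)-6-[(tert-butyldimethylsilyl)oxy]-4-methyl-3,6-dihydro-2H-pyran-2-carboxylate F3, whose acetal centre is inconsequential. Ionic reduction (Et3SiH, BF3·OEt2, CH2Cl2, −78 °C) delivers hydride to the acetal carbon C8 of the allylic oxocarbenium ion. The fallback comes back to the route at 3.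

Step 4 (C8–C9 coupling). The Grignard reagent may attack the activated α-acyloxy ester, or deprotonate C4 and cause racemisation or acyl migration. Some SN2′ substitution at C6 may also occur. The fallback replaces the hard carbanion with an ester-tolerant organozinc reagent under cobalt catalysis, a combination known to substitute neryl-type allylic halides in the SN2 sense with retention of geometry. It sets out from 7 and 5. A Finkelstein exchange (NaI, acetone) gives [(2R)-3-iodo-2-methylpropoxy](triethyl)silane F4. Zinc insertion (Zn, LiCl, THF) gives {(2R)-2-methyl-3-[(triethylsilyl)oxy]propyl}zinc iodide F5. This is coupled with 5 (CoBr2 10 mol %, THF/NMP, −10 °C). The fallback comes back to the route at 9, which is desilylated to 10 by the acid treatment of step 4.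

**Further compounds**
F1 | step 2 | ethyl (2S,4Z)-6-bromo-2-hydroxy-4-methylhex-4-enoate | CCOC(=O)[C@@H](O)C/C(C)=C\CBr
F2 | step 1 | tert-butyl(dimethyl){[(1E)-3-methylbuta-1,3-dien-1-yl]oxy}silane | C=C(C)/C=C/O[Si](C)(C)C(C)(C)C
F3 | step 1 | ethyl (2S)-6-[(tert-butyldimethylsilyl)oxy]-4-methyl-3,6-dihydro-2H-pyran-2-carboxylate | CCOC(=O)[C@@H]1CC(C)=CC(O[Si](C)(C)C(C)(C)C)O1
F4 | step 4 | [(2R)-3-iodo-2-methylpropoxy](triethyl)silane | IC[C@H](C)CO[Si](CC)(CC)CC
F5 | step 4 | {(2R)-2-methyl-3-[(triethylsilyl)oxy]propyl}zinc iodide | I[Zn]C[C@H](C)CO[Si](CC)(CC)CC
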